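**Retrosynthetic overview**

1. The route rests on the E-trisubstituted C2'=C3' alkene: C3' carries a methyl group, and only the C1' methylene separates the alkene from the hydroquinone ring (ring A). Cutting C1'–C2' and C3'–CH3 together gives benzylic chloride 26, Me3Al (5) and terminal alkyne 20 (C2'–C16').
2. The C5' ketone is carried through the coupling as a free allylic alcohol. Oxidation and removal of three TBS groups come last, so the base-sensitive skipped dienone exists only in the final two steps.
3. Alkyne 20 is built as follows: C4'–C5' by zinc propargylation of Z-enal 17; Z-C6'=C7' by syn-carbocupration of propyne; E-C10'=C11' by methylalumination and oxirane opening; (R)-C13' by catalytic asymmetric propargylation of 3-methylbut-2-enal.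
4. Chloride 26 comes from 3-methylsalicylic acid by Elbs hydroxylation, silylation, reduction and chlorination.
5. No ring is formed; ring A is bought with the starting acid.

Key step: step 12

Assumption: the (R)-configured phosphoric acid catalyst is taken to deliver the (R)-carbinol 3, as it does with aryl and cinnamyl-type aldehydes. If Mosher ester analysis of 3 shows the opposite sense, the (S)-catalyst is used and nothing else changes.

**Route**

Step 1
Reactants: 1 3-methylbut-2-enal; 2 allenylboronic acid pinacol ester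
Product: 3 (4R)-6-methylhept-5-en-1-yn-4-ol
Conditions: (R)-3,3'-bis(2,4,6-triisopropylphenyl)-1,1'-binaphthyl-2,2'-diyl hydrogen phosphate (5 mol%), 4 Å MS, toluene, −20 to 0 °C; aqueous work-up
Reagents that add atoms: none
Why: Chiral phosphoric acid-catalysed propargylboration, in which the acid holds the boronate oxygen and the formyl hydrogen in a closed six-membered transition state so that the allenyl group adds with SE2' transposition to one aldehyde face, which sets C13' as R.

Step 2
Reactants: 3 (4R)-6-methylhept-5-en-1-yn-4-ol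
Product: 4 tert-butyldimethyl{[(4R)-6-methylhept-5-en-1-yn-4-yl]oxy}silane
Conditions: TBSCl, imidazole, DMF, rt
Reagents that add atoms: tert-butyldimethylsilyl chloride, CC(C)(C)[Si](C)(C)Cl
Why: Standard silylation of a secondary alcohol under imidazole catalysis, which leaves the alkyne and the stereocentre untouched.

Step 3
Reactants: 4 TBS ether of (4R)-6-methylhept-5-en-1-yn-4-ol; 5 trimethylaluminium; 6 oxirane
Product: 9 (3E,6R)-6-(tert-butyldimethylsilyloxy)-4,8-dimethylnona-3,7-dien-1-ol, via alkenyldimethylalane 7 (not isolated), via lithium alkenylalanate 8 (not isolated)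
Conditions: Me3Al (2 equiv), Cp2ZrCl2 (0.2 equiv), CH2Cl2, 0 °C to rt; volatiles removed; n-BuLi, hexane, −78 to 0 °C; oxirane, THF, −30 °C to rt
Reagents that add atoms: none
Why: Zirconium-catalysed syn-methylalumination of the terminal alkyne (Negishi carboalumination) places CH3 on C11' and aluminium on C10', and the derived alanate opens oxirane with retention of alkene geometry, as in the known preparation of homogeraniol-type alcohols.

Step 4
Reactants: 9 (3E,6R)-6-(tert-butyldimethylsilyloxy)-4,8-dimethylnona-3,7-dien-1-ol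
Product: 10 (3E,6R)-6-(tert-butyldimethylsilyloxy)-1-iodo-4,8-dimethylnona-3,7-diene
Conditions: I2, PPh3, imidazole, CH2Cl2, 0 °C
Reagents that add atoms: iodine, II
Why: Appel-type iodination of a primary alcohol under neutral buffered conditions, which the allylic silyl ether and both alkenes tolerate.

Step 5
Reactants: 10 (3E,6R)-6-(tert-butyldimethylsilyloxy)-1-iodo-4,8-dimethylnona-3,7-diene; 11 propyne
Product: 15 (1Z,5E,8R)-8-(tert-butyldimethylsilyloxy)-1-iodo-2,6,10-trimethylundeca-1,5,9-triene, via alkylmagnesium iodide 12 (not isolated), via alkylcopper 13 (not isolated), via Z-alkenylcopper 14 (not isolated)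
Conditions: Mg, Et2O, rt; CuBr·SMe2 (1 equiv), Et2O/Me2S, −45 °C; propyne (excess), −25 °C; I2, THF, −78 to 0 °C
Reagents that add atoms: iodine, II
Why: Normant carbocupration, in which the alkylcopper adds syn across propyne with the alkyl group on the methyl-bearing carbon and iodinolysis proceeds with retention, so the C8' chain and iodine end up cis (Z-C6'=C7').

Step 6
Reactants: 15 (1Z,5E,8R)-8-(tert-butyldimethylsilyloxy)-1-iodo-2,6,10-trimethylundeca-1,5,9-triene
Product: 17 (2Z,6E,9R)-9-(tert-butyldimethylsilyloxy)-3,7,11-trimethyldodeca-2,6,10-trienal, via Z-alkenyllithium 16 (not isolated)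
Conditions: t-BuLi (2.1 equiv), Et2O, −78 °C; DMF, −78 to 0 °C; inverse quench into cold aqueous NaH2PO4
Reagents that add atoms: N,N-dimethylformamide, CN(C)C=O
Why: Iodine–lithium exchange gives a configurationally stable alkenyllithium that is formylated with retention (Bouveault formylation), and the cold acidic quench protonates the liberated dimethylamine before it can isomerise the Z-enal.

Step 7
Reactants: 17 (2Z,6E,9R)-9-(tert-butyldimethylsilyloxy)-3,7,11-trimethyldodeca-2,6,10-trienal; 18 propargyl bromide
Product: 20 (5Z,9E,12R)-12-(tert-butyldimethylsilyloxy)-6,10,14-trimethylpentadeca-5,9,13-trien-1-yn-4-ol as a mixture of C4 epimers, via allenylzinc bromide 19 (not isolated)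
Conditions: Zn dust (activated), THF, 0 °C; aqueous NH4Cl work-up; minor allenyl carbinol removed by chromatography
Reagents that add atoms: none
Why: Barbier-type zinc propargylation, in which allenylzinc bromide adds 1,2 to the enal through an SE2' transition state to give the homopropargylic alcohol, and the uncontrolled C5' centre does not matter because it is oxidised in step 13.

Step 8
Reactants: 21 3-methylsalicylic acid
Product: 23 2,5-dihydroxy-3-methylbenzoic acid, via aryl sulfate 22 (not isolated)
Conditions: K2S2O8, aqueous NaOH, 0 °C to rt; then aqueous HCl, 90 °C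
Reagents that add atoms: potassium peroxodisulfate, [K+].[K+].[O-]S(=O)(=O)OOS(=O)(=O)[O-]
Why: Elbs persulfate oxidation, in which the phenoxide is attacked by peroxodisulfate at the only free position para to the hydroxyl and acid hydrolysis of the aryl sulfate releases the hydroquinone.

Step 9
Reactants: 23 2,5-dihydroxy-3-methylbenzoic acid
Product: 24 tert-butyldimethylsilyl 2,5-bis(tert-butyldimethylsilyloxy)-3-methylbenzoate
Conditions: TBSCl (3.6 equiv), imidazole, DMAP (cat.), DMF, 50 °C
Reagents that add atoms: tert-butyldimethylsilyl chloride, CC(C)(C)[Si](C)(C)Cl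
Why: Exhaustive silylation of both phenols and the acid, as is known for salicylic acids, with mild heating to drive the hindered C2 phenol to completion.

Step 10
Reactants: 24 tert-butyldimethylsilyl 2,5-bis(tert-butyldimethylsilyloxy)-3-methylbenzoate
Product: 25 [2,5-bis(tert-butyldimethylsilyloxy)-3-methylphenyl]methanol
Conditions: i-Bu2AlH (3 equiv), CH2Cl2, −78 to −20 °C; aqueous potassium sodium tartrate
Reagents that add atoms: none
Why: Hydride reduction of the silyl ester to the benzylic alcohol, where the weakly nucleophilic aluminium alkoxide formed at low temperature should not trigger aryl-to-benzyl silyl migration.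

Step 11
Reactants: 25 [2,5-bis(tert-butyldimethylsilyloxy)-3-methylphenyl]methanol
Product: 26 2,5-bis(tert-butyldimethylsilyloxy)-3-methylbenzyl chloride
Conditions: PPh3, N-chlorosuccinimide, THF, 0 °C to rt; short silica plug, used at once
Reagents that add atoms: N-chlorosuccinimide, O=C1CCC(=O)N1Cl
Why: Appel-type chlorination through the alkoxyphosphonium salt under neutral conditions, which avoids the acid and base that would cleave or shift the aryl silyl ethers.

Step 12
Reactants: 20 homopropargylic alcohol (C2'–C16' alkyne); 5 trimethylaluminium; 26 2,5-bis(tert-butyldimethylsilyloxy)-3-methylbenzyl chloride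
Product: 28 (2E,6Z,10E,13R)-1-[2,5-bis(tert-butyldimethylsilyloxy)-3-methylphenyl]-13-(tert-butyldimethylsilyloxy)-3,7,11,15-tetramethylhexadeca-2,6,10,14-tetraen-5-ol as a mixture of C5 epimers, via alkenyldimethylalane 27 (not isolated)
Conditions: Me3Al (3 equiv), Cp2ZrCl2 (0.25 equiv), CH2Cl2, 0 °C to rt; volatiles removed, THF; 26 (1.2 equiv), NiCl2(PPh3)2 (5 mol%) pre-reduced with n-BuLi (10 mol%), THF, 0 °C to rt; aqueous potassium sodium tartrate
Reagents that add atoms: none
Why: Me3Al first turns the C5' hydroxyl into its dimethylaluminium alkoxide, then a cationic methylzirconocene formed from Cp2ZrCl2 and Me3Al delivers CH3 to C3' and the metal to C2' on the same face of the terminal alkyne, and zirconium-to-aluminium exchange gives alkenylalane 27. Zerovalent nickel, made from NiCl2(PPh3)2 and n-BuLi, inserts into the benzylic C–Cl bond of 26, accepts the alkenyl group from aluminium and eliminates reductively with retention to form C1'–C2'. The closest known reaction type is zirconocene-catalysed methylalumination of a terminal alkyne followed by nickel-catalysed coupling of the alkenylalane with a benzylic chloride, as used for polyprenylated quinones; here it forms two skeletal bonds, closes no ring and creates no stereocentre. The step needs methyl delivery to the internal carbon and E geometry, which the syn-specific addition to a terminal alkyne and the stereoretentive coupling secure, and the benzylic electrophile has no allylic terminus, so neither SN2' attack nor geometric scrambling can occur at the new bond. The chelation-driven syn-to-anti isomerisation of homopropargylic alkoxy alanes needs prolonged heating, so the sequence is kept at or below room temperature, and excess Me3Al is stripped before the coupling so that methyl transfer to 26 does not compete. The C13' silyl ether and the three trisubstituted alkenes are inert, and the C5' epimer mixture is erased in step 13.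

Step 13
Reactants: 28 tris-TBS C5' alcohol
Product: 29 (2E,6Z,10E,13R)-1-[2,5-bis(tert-butyldimethylsilyloxy)-3-methylphenyl]-13-(tert-butyldimethylsilyloxy)-3,7,11,15-tetramethylhexadeca-2,6,10,14-tetraen-5-one
Conditions: Dess–Martin periodinane, NaHCO3, CH2Cl2, 0 °C
Reagents that add atoms: none
Why: Dess–Martin oxidation of the secondary allylic alcohol under buffered, non-basic conditions should give the ketone without moving the C2'=C3' bond into conjugation or isomerising the Z-C6'=C7' bond.

Step 14
Reactants: 29 tris-TBS ketone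
Product: 30 (2E,6Z,10E,13R)-1-(2,5-dihydroxy-3-methylphenyl)-13-hydroxy-3,7,11,15-tetramethylhexadeca-2,6,10,14-tetraen-5-one (CNP0251818.2)
Conditions: Bu4NF/AcOH (1:1, 4 equiv), THF, 0 °C to rt, argon; pH 6 buffer with a little Na2S2O4 on work-up
Reagents that add atoms: none
Why: Fluoride desilylation cleaves the two aryl ethers and the secondary allylic ether, while the acetic acid buffer keeps the phenoxides protonated so that the skipped dienone is not deprotonated at C4' and the hydroquinone is not air-oxidised.

**Compound list**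

1 | 3-methylbut-2-enal | CC(C)=CC=O | starting material
2 | allenylboronic acid pinacol ester (4,4,5,5-tetramethyl-2-propa-1,2-dienyl-1,3,2-dioxaborolane) | C=C=CB1OC(C)(C)C(C)(C)O1 | starting material
3 | (4R)-6-methylhept-5-en-1-yn-4-ol | CC(C)=C[C@H](O)CC#C | intermediate
4 | tert-butyldimethyl{[(4R)-6-methylhept-5-en-1-yn-4-yl]oxy}silane | CC(C)=C[C@H](O[Si](C)(C)C(C)(C)C)CC#C | intermediate
5 | trimethylaluminium | C[Al](C)C | starting material
6 | oxirane | C1CO1 | starting material
7 | dimethyl[(1E,4R)-4-(tert-butyldimethylsilyloxy)-2,6-dimethylhepta-1,5-dien-1-yl]alane (not isolated) | CC(C)=C[C@H](O[Si](C)(C)C(C)(C)C)C/C(C)=C/[Al](C)C | intermediate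
8 | lithium butyl(dimethyl)[(1E,4R)-4-(tert-butyldimethylsilyloxy)-2,6-dimethylhepta-1,5-dien-1-yl]aluminate (not isolated) | CC(C)=C[C@H](O[Si](C)(C)C(C)(C)C)C/C(C)=C/[Al-](C)(C)CCCC.[Li+] | intermediate
9 | (3E,6R)-6-(tert-butyldimethylsilyloxy)-4,8-dimethylnona-3,7-dien-1-ol | CC(C)=C[C@H](O[Si](C)(C)C(C)(C)C)C/C(C)=C/CCO | intermediate
10 | (3E,6R)-6-(tert-butyldimethylsilyloxy)-1-iodo-4,8-dimethylnona-3,7-diene | CC(C)=C[C@H](O[Si](C)(C)C(C)(C)C)C/C(C)=C/CCI | intermediate
11 | propyne | CC#C | starting material
12 | [(3E,6R)-6-(tert-butyldimethylsilyloxy)-4,8-dimethylnona-3,7-dien-1-yl]magnesium iodide (not isolated) | CC(C)=C[C@H](O[Si](C)(C)C(C)(C)C)C/C(C)=C/CC[Mg]I | intermediate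
13 | [(3E,6R)-6-(tert-butyldimethylsilyloxy)-4,8-dimethylnona-3,7-dien-1-yl]copper, as its Me2S and magnesium halide complex (not isolated) | CC(C)=C[C@H](O[Si](C)(C)C(C)(C)C)C/C(C)=C/CC[Cu] | intermediate
14 | [(1Z,5E,8R)-8-(tert-butyldimethylsilyloxy)-2,6,10-trimethylundeca-1,5,9-trien-1-yl]copper (not isolated) | CC(C)=C[C@H](O[Si](C)(C)C(C)(C)C)C/C(C)=C/CC/C(C)=C\[Cu] | intermediate
15 | (1Z,5E,8R)-8-(tert-butyldimethylsilyloxy)-1-iodo-2,6,10-trimethylundeca-1,5,9-triene | CC(C)=C[C@H](O[Si](C)(C)C(C)(C)C)C/C(C)=C/CC/C(C)=C\I | intermediate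
16 | [(1Z,5E,8R)-8-(tert-butyldimethylsilyloxy)-2,6,10-trimethylundeca-1,5,9-trien-1-yl]lithium (not isolated) | CC(C)=C[C@H](O[Si](C)(C)C(C)(C)C)C/C(C)=C/CC/C(C)=C\[Li] | intermediate
17 | (2Z,6E,9R)-9-(tert-butyldimethylsilyloxy)-3,7,11-trimethyldodeca-2,6,10-trienal | CC(C)=C[C@H](O[Si](C)(C)C(C)(C)C)C/C(C)=C/CC/C(C)=C\C=O | intermediate
18 | propargyl bromide (3-bromoprop-1-yne) | C#CCBr | starting material
19 | allenylzinc bromide (not isolated) | C=C=C[Zn]Br | intermediate
20 | (5Z,9E,12R)-12-(tert-butyldimethylsilyloxy)-6,10,14-trimethylpentadeca-5,9,13-trien-1-yn-4-ol, both C4 epimers (C2'–C16' alkyne, free C5' hydroxyl) | CC(C)=C[C@H](O[Si](C)(C)C(C)(C)C)C/C(C)=C/CC/C(C)=C\C(O)CC#C | intermediate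
21 | 3-methylsalicylic acid (2-hydroxy-3-methylbenzoic acid) | Cc1cccc(C(=O)O)c1O | starting material
22 | potassium 3-carboxy-4-hydroxy-5-methylphenyl sulfate (not isolated) | Cc1cc(OS(=O)(=O)[O-])cc(C(=O)O)c1O.[K+] | intermediate
23 | 2,5-dihydroxy-3-methylbenzoic acid | Cc1cc(O)cc(C(=O)O)c1O | intermediate
24 | tert-butyldimethylsilyl 2,5-bis(tert-butyldimethylsilyloxy)-3-methylbenzoate | Cc1cc(O[Si](C)(C)C(C)(C)C)cc(C(=O)O[Si](C)(C)C(C)(C)C)c1O[Si](C)(C)C(C)(C)C | intermediate
25 | [2,5-bis(tert-butyldimethylsilyloxy)-3-methylphenyl]methanol | Cc1cc(O[Si](C)(C)C(C)(C)C)cc(CO)c1O[Si](C)(C)C(C)(C)C | intermediate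
26 | 2,5-bis(tert-butyldimethylsilyloxy)-3-methylbenzyl chloride | ClCc1cc(O[Si](C)(C)C(C)(C)C)cc(C)c1O[Si](C)(C)C(C)(C)C | intermediate
27 | (1E,5Z,9E,12R)-alkenyldimethylalane derived from 20, with the C5' oxygen as its dimethylaluminium alkoxide (not isolated) | CC(C)=C[C@H](O[Si](C)(C)C(C)(C)C)C/C(C)=C/CC/C(C)=C\C(O[Al](C)C)C/C(C)=C/[Al](C)C | intermediate
28 | (2E,6Z,10E,13R)-1-[2,5-bis(tert-butyldimethylsilyloxy)-3-methylphenyl]-13-(tert-butyldimethylsilyloxy)-3,7,11,15-tetramethylhexadeca-2,6,10,14-tetraen-5-ol, both C5 epimers | CC(C)=C[C@H](O[Si](C)(C)C(C)(C)C)C/C(C)=C/CC/C(C)=C\C(O)C/C(C)=C/Cc1cc(O[Si](C)(C)C(C)(C)C)cc(C)c1O[Si](C)(C)C(C)(C)C | intermediate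
29 | (2E,6Z,10E,13R)-1-[2,5-bis(tert-butyldimethylsilyloxy)-3-methylphenyl]-13-(tert-butyldimethylsilyloxy)-3,7,11,15-tetramethylhexadeca-2,6,10,14-tetraen-5-one | CC(C)=C[C@H](O[Si](C)(C)C(C)(C)C)C/C(C)=C/CC/C(C)=C\C(=O)C/C(C)=C/Cc1cc(O[Si](C)(C)C(C)(C)C)cc(C)c1O[Si](C)(C)C(C)(C)C | intermediate
30 | (2E,6Z,10E,13R)-1-(2,5-dihydroxy-3-methylphenyl)-13-hydroxy-3,7,11,15-tetramethylhexadeca-2,6,10,14-tetraen-5-one | CC(C)=C[C@H](O)C/C(C)=C/CC/C(C)=C\C(=O)C/C(C)=C/Cc1cc(O)cc(C)c1O | target

**Step count**

Total: 14 steps. Longest linear sequence: 10 steps (steps 1–7, then 12–14); the arene branch (steps 8–11) joins at step 12.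

**Steps most likely to fail**

Step 12. Three processes could erode the one-pot coupling: methyl transfer from residual methylaluminium species to the benzylic chloride; sluggish transfer of the alkenyl group from the internally chelated alkoxy alane to nickel; and partial loss of E geometry through alkoxide-assisted isomerisation of the alane. The fallback inverts the polarity of the same bond and sets out from 20 and 26. The methylalumination of 20 is run as before but quenched with I2 at −30 °C to give the isolable vinyl iodide (1E,5Z,9E,12R)-12-(tert-butyldimethylsilyloxy)-1-iodo-2,6,10,14-tetramethylpentadeca-1,5,9,13-tetraen-4-ol F1, whose geometry can be checked and purified. Chloride 26 is converted with Zn dust and LiCl in THF into [2,5-bis(tert-butyldimethylsilyloxy)-3-methylbenzyl]zinc chloride F2. A Negishi coupling of F1 with excess F2 under zerovalent palladium (Pd(PPh3)4, THF, rt) then forms C1'–C2' and returns to the route at 28.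

Step 5. Wurtz dimerisation during Grignard formation, deprotonation of propyne in place of addition, or incomplete carbocupration would cut the supply of the Z-vinyl iodide. The fallback builds the Z-C6'=C7' unit from a preformed Z-iodoalkene and runs from 10 to 17, bypassing 15. Commercial but-2-yn-1-ol is treated with NaAlH2(OCH2CH2OMe)2 and then I2 to give (Z)-3-iodobut-2-en-1-ol F3. Iodide 10 is converted with t-BuLi and B-methoxy-9-borabicyclo[3.3.1]nonane into the lithium B-alkyl-B-methoxy-9-borabicyclononane ate complex F4. A B-alkyl Suzuki–Miyaura coupling of F4 with F3 (PdCl2(dppf), aqueous K3PO4, DMF, rt) proceeds with retention to give (2Z,6E,9R)-9-(tert-butyldimethylsilyloxy)-3,7,11-trimethyldodeca-2,6,10-trien-1-ol F5. Oxidation with MnO2 in CH2Cl2 returns to the route at 17.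

Step 14. Fluoride-generated phenoxide could deprotonate C4' and move the C2'=C3' bond into conjugation, the Z-enone could isomerise, or the free hydroquinone could oxidise in air while the hindered C13' ether is still being cleaved. The fallback keeps base away from the skipped dienone and finishes by a reduction instead; it sets out from 28 and rejoins at 30. With no ketone yet present, Bu4NF (2.2 equiv, THF, −20 to 0 °C) removes only the two aryl silyl groups to give the hydroquinone 2-[(2E,6Z,10E,13R)-13-(tert-butyldimethylsilyloxy)-5-hydroxy-3,7,11,15-tetramethylhexadeca-2,6,10,14-tetraenyl]-6-methylbenzene-1,4-diol F6. Excess MnO2 in CH2Cl2 oxidises the hydroquinone to the benzoquinone and the C5' allylic alcohol to the enone in one operation, with C13' still protected, giving the quinone enone silyl ether F7. HF·pyridine buffered with pyridine in THF removes the C13' silyl group under weakly acidic conditions to give the quinone enone alcohol F8. Aqueous Na2S2O4 in a two-phase mixture with EtOAc reduces the quinone to the hydroquinone 30.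

**Further compounds**

F1 | step 12 | (1E,5Z,9E,12R)-12-(tert-butyldimethylsilyloxy)-1-iodo-2,6,10,14-tetramethylpentadeca-1,5,9,13-tetraen-4-ol, both C4 epimers | CC(C)=C[C@H](O[Si](C)(C)C(C)(C)C)C/C(C)=C/CC/C(C)=C\C(O)C/C(C)=C/I
F2 | step 12 | [2,5-bis(tert-butyldimethylsilyloxy)-3-methylbenzyl]zinc chloride | Cl[Zn]Cc1cc(O[Si](C)(C)C(C)(C)C)cc(C)c1O[Si](C)(C)C(C)(C)C
F3 | step 5 | (Z)-3-iodobut-2-en-1-ol | C/C(I)=C/CO
F4 | step 5 | lithium B-[(3E,6R)-6-(tert-butyldimethylsilyloxy)-4,8-dimethylnona-3,7-dien-1-yl]-B-methoxy-9-borabicyclo[3.3.1]nonane ate complex | CC(C)=C[C@H](O[Si](C)(C)C(C)(C)C)C/C(C)=C/CC[B-]1(OC)C2CCCC1CCC2.[Li+]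
F5 | step 5 | (2Z,6E,9R)-9-(tert-butyldimethylsilyloxy)-3,7,11-trimethyldodeca-2,6,10-trien-1-ol | CC(C)=C[C@H](O[Si](C)(C)C(C)(C)C)C/C(C)=C/CC/C(C)=C\CO
F6 | step 14 | 2-[(2E,6Z,10E,13R)-13-(tert-butyldimethylsilyloxy)-5-hydroxy-3,7,11,15-tetramethylhexadeca-2,6,10,14-tetraenyl]-6-methylbenzene-1,4-diol, both C5 epimers | CC(C)=C[C@H](O[Si](C)(C)C(C)(C)C)C/C(C)=C/CC/C(C)=C\C(O)C/C(C)=C/Cc1cc(O)cc(C)c1O
F7 | step 14 | 2-[(2E,6Z,10E,13R)-13-(tert-butyldimethylsilyloxy)-3,7,11,15-tetramethyl-5-oxohexadeca-2,6,10,14-tetraenyl]-6-methyl-1,4-benzoquinone | CC(C)=C[C@H](O[Si](C)(C)C(C)(C)C)C/C(C)=C/CC/C(C)=C\C(=O)C/C(C)=C/CC1=CC(=O)C=C(C)C1=O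
F8 | step 14 | 2-[(2E,6Z,10E,13R)-13-hydroxy-3,7,11,15-tetramethyl-5-oxohexadeca-2,6,10,14-tetraenyl]-6-methyl-1,4-benzoquinone | CC(C)=C[C@H](O)C/C(C)=C/CC/C(C)=C\C(=O)C/C(C)=C/CC1=CC(=O)C=C(C)C1=O
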